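**Plan**

- The target has no stereocentre and both alkenes carry geminal methyl groups, so no configuration has to be set.
- Retrosynthesis first removes the O-protecting groups and the C3–O bond, then cuts three bonds of ring C: O1–C8a, C4–C4a and O1–C2.
- This is possible because ring A carries O1 (on C8a) and the C4 carbonyl (on C4a) on adjacent carbons, with the C5 oxygen on the next carbon. That is the 1,2-oxygen/acyl pattern left when a carboxyl C–O bond adds across a 3-alkoxybenzyne.
- The two halves are a ring A silylaryl triflate (from phloroglucinol) and a ring B arylpropiolic acid. The acid is cut at the aryl–alkyne bond and at the two aryl–CH2 bonds (4-iodophenol, two molecules of prenyl bromide, propiolic acid).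
- Forward: rings A and B are bought, ring C is formed in one operation by fluoride-induced aryne insertion and oxa-Michael closure, then C3 is hydroxylated and the MOM ethers are removed.

Key step: step 8

**Route**

Step 1
Reactants: 1 phloroglucinol (benzene-1,3,5-triol)
Product: 3 3,5-bis(methoxymethoxy)phenol, via 5-(methoxymethoxy)benzene-1,3-diol 2 (not isolated)
Conditions: MOMCl (2.0 equiv), i-Pr2NEt (2.2 equiv), DMF, 0 °C to rt; chromatography
Reagents that add atoms: chloromethyl methyl ether (MOMCl), COCCl
Why: Williamson-type O-alkylation (MOM protection) of a threefold-symmetric triol, in which all hydroxyls are equivalent, so only the degree of etherification has to be controlled by stoichiometry and the bis-ether is separated from mono- and tris-ether, the mono-ether being resubmitted.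

Step 2
Reactants: 3 3,5-bis(methoxymethoxy)phenol
Product: 4 2-bromo-3,5-bis(methoxymethoxy)phenol
Conditions: NBS (1.0 equiv), CH2Cl2, −78 to −20 °C
Reagents that add atoms: N-bromosuccinimide (NBS), O=C1CCC(=O)N1Br
Why: Electrophilic aromatic bromination in a non-polar solvent at low temperature, where NBS is delivered through a hydrogen bond to the free phenol and the two equivalent ortho carbons are less shielded than C4 between the two MOM ethers, so the 2-bromo isomer should predominate as with other 3,5-dialkoxyphenols.

Step 3
Reactants: 4 2-bromo-3,5-bis(methoxymethoxy)phenol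
Product: 5 [2-bromo-3,5-bis(methoxymethoxy)phenoxy]trimethylsilane
Conditions: HMDS, THF, 70 °C; volatiles removed in vacuo, residue used crude
Reagents that add atoms: hexamethyldisilazane (HMDS), C[Si](C)(C)N[Si](C)(C)C
Why: O-Silylation of a phenol with HMDS, driven by loss of ammonia and leaving only volatile by-products, so the moisture-sensitive aryl silyl ether can be carried on without purification.

Step 4
Reactants: 5 [2-bromo-3,5-bis(methoxymethoxy)phenoxy]trimethylsilane
Product: 8 3,5-bis(methoxymethoxy)-2-(trimethylsilyl)phenyl trifluoromethanesulfonate, via 2-lithioaryl silyl ether 6 (not isolated), via lithium 2-silylphenoxide 7 (not isolated)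
Conditions: n-BuLi (1.1 equiv), THF, −100 to −80 °C; then Tf2O (1.2 equiv), −100 to −80 °C; cold aq. NaHCO3
Reagents that add atoms: trifluoromethanesulfonic anhydride (Tf2O), O=S(=O)(OS(=O)(=O)C(F)(F)F)C(F)(F)F
Why: Bromine–lithium exchange outruns ring deprotonation at −100 °C, the aryl anion takes the silyl group from the neighbouring oxygen (retro-Brook 1,3-O-to-C shift) and the released lithium phenoxide is trapped as the triflate, the standard one-flask entry to ortho-silylaryl triflates.

Step 5
Reactants: 9 4-iodophenol; 10 prenyl bromide (1-bromo-3-methylbut-2-ene)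
Product: 12 4-iodo-2,6-bis(3-methylbut-2-enyl)phenol, via 4-iodo-2-(3-methylbut-2-enyl)phenol 11 (not isolated)
Conditions: prenyl bromide (3 equiv in total, added in portions), aq. NaOH (2 M), rt, vigorous stirring; acidification, chromatography
Reagents that add atoms: prenyl bromide (a second molecule of compound 10, consumed in the alkylation of 11), CC(C)=CCBr
Why: Two successive ortho C-alkylations of an ambident phenoxide, each consuming one molecule of the bromide, in which water solvates the oxygen terminus and suppresses ether formation, iodine blocks the para carbon, and direct SN2 displacement at the primary allylic bromide places unrearranged prenyl groups on both ortho carbons, as is usual for para-substituted phenoxides.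

Step 6
Reactants: 12 4-iodo-2,6-bis(3-methylbut-2-enyl)phenol
Product: 13 5-iodo-2-(methoxymethoxy)-1,3-bis(3-methylbut-2-enyl)benzene
Conditions: NaH (1.3 equiv), DMF, 0 °C; then MOMCl (1.3 equiv), 0 °C to rt
Reagents that add atoms: chloromethyl methyl ether (MOMCl), COCCl
Why: Williamson etherification (MOM protection) of the sodium phenoxide, which in DMF is nucleophilic enough to react despite the two flanking prenyl groups, and which masks the only acidic proton before the coupling, aryne and LiN(i-Pr)2 steps.

Step 7
Reactants: 13 5-iodo-2-(methoxymethoxy)-1,3-bis(3-methylbut-2-enyl)benzene; 14 propiolic acid (prop-2-ynoic acid)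
Product: 15 3-[4-(methoxymethoxy)-3,5-bis(3-methylbut-2-enyl)phenyl]prop-2-ynoic acid
Conditions: Pd(PPh3)4 (5 mol %), DBU (2.5 equiv), DMSO, 30 °C; cold aq. citric acid work-up
Reagents that add atoms: none
Why: Copper-free Sonogashira coupling of an unhindered aryl iodide with propiolic acid on a zerovalent palladium catalyst, under DBU/DMSO conditions known to stop at the arylpropiolic acid without decarboxylation and to which the MOM ether and prenyl alkenes are inert.

Step 8
Reactants: 8 3,5-bis(methoxymethoxy)-2-(trimethylsilyl)phenyl trifluoromethanesulfonate (1.5 equiv); 15 3-[4-(methoxymethoxy)-3,5-bis(3-methylbut-2-enyl)phenyl]prop-2-ynoic acid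
Product: 18 5,7-bis(methoxymethoxy)-2-[4-(methoxymethoxy)-3,5-bis(3-methylbut-2-enyl)phenyl]chromen-4-one, via 3,5-bis(methoxymethoxy)benzyne 16 (not isolated), via ortho-hydroxyaryl ynone 17 (not isolated)
Conditions: CsF (4 equiv), THF, 125 °C, sealed tube
Reagents that add atoms: none
Why: Fluoride removes the silyl group of 8 and triflate leaves to give aryne 16; the caesium carboxylate of 15 adds through oxygen to the aryne carbon remote from the flanking MOM ether, the aryl anion formed beside that ether attacks the ester carbonyl (4-exo-trig) and the strained benzoxetene opens to the ortho-acylphenoxide of 17, a net insertion of the aryne into the carboxyl C–O bond that forms O1–C8a and C4–C4a. The phenoxide then closes ring C by 6-endo-dig oxa-Michael addition to the ynone (O1–C2), and the C3 carbanion takes up the proton originally supplied by the acid. The closest known reaction is the fluoride-induced C–O insertion of arynes into carboxylic acids, which with 3-arylpropiolic acids is known to continue to flavones in the same flask. No stereocentre is created. Two selectivities are needed: the regiochemistry of aryne attack, secured because the inductively withdrawing C–O bond at C3 of the aryne polarises and distorts the triple bond so that the nucleophile enters at C1 and the charge develops at C2, which places the carbonyl next to the future C5 oxygen; and 6-endo over 5-exo closure, secured by the ynone polarisation that directs the phenoxide to the β-carbon and by the stability of the aromatic pyranone at 125 °C. The medium is basic and non-oxidising, so the three MOM ethers and both prenyl alkenes should pass unchanged.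

Step 9
Reactants: 18 5,7-bis(methoxymethoxy)-2-[4-(methoxymethoxy)-3,5-bis(3-methylbut-2-enyl)phenyl]chromen-4-one
Product: 21 3-hydroxy-5,7-bis(methoxymethoxy)-2-[4-(methoxymethoxy)-3,5-bis(3-methylbut-2-enyl)phenyl]chromen-4-one, via 3-lithioflavone 19 (not isolated), via lithium trimethoxyborate 20 (not isolated)
Conditions: LiN(i-Pr)2 (1.2 equiv), THF, −78 °C; B(OMe)3 (3 equiv), −78 to 0 °C; then 30% H2O2, NaH2PO4/Na2HPO4 buffer (pH 7), 0 °C to rt
Reagents that add atoms: hydrogen peroxide, OO
Why: Deprotonation at C3 (the vinylic C–H alpha to the C4 carbonyl, with lithium held by the carbonyl oxygen), borylation and boron-to-oxygen 1,2-migration with neutral peroxide make up the known lithiation–borylation–oxidation route from 5,7-dialkoxyflavones to flavonols, and peroxide at pH 7 does not epoxidise the prenyl alkenes.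

Step 10
Reactants: 21 3-hydroxy-5,7-bis(methoxymethoxy)-2-[4-(methoxymethoxy)-3,5-bis(3-methylbut-2-enyl)phenyl]chromen-4-one
Product: 22 3,5,7-trihydroxy-2-[4-hydroxy-3,5-bis(3-methylbut-2-enyl)phenyl]chromen-4-one (target)
Conditions: aq. HCl (3 M)/MeOH, 45 °C, stopped at full conversion
Reagents that add atoms: none
Why: Acid-catalysed acetal exchange (MOM cleavage) in methanol frees the three phenols, under conditions mild and brief enough that the ortho-prenyl phenol should not close to a chroman.

**Compound list**

1 | phloroglucinol (benzene-1,3,5-triol) | Oc1cc(O)cc(O)c1 | starting material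
2 | 5-(methoxymethoxy)benzene-1,3-diol | COCOc1cc(O)cc(O)c1 | intermediate
3 | 3,5-bis(methoxymethoxy)phenol | COCOc1cc(O)cc(OCOC)c1 | intermediate
4 | 2-bromo-3,5-bis(methoxymethoxy)phenol | COCOc1cc(O)c(Br)c(OCOC)c1 | intermediate
5 | [2-bromo-3,5-bis(methoxymethoxy)phenoxy]trimethylsilane | COCOc1cc(O[Si](C)(C)C)c(Br)c(OCOC)c1 | intermediate
6 | [2-lithio-3,5-bis(methoxymethoxy)phenoxy]trimethylsilane | COCOc1cc(O[Si](C)(C)C)c([Li])c(OCOC)c1 | intermediate
7 | lithium 3,5-bis(methoxymethoxy)-2-(trimethylsilyl)phenoxide | COCOc1cc(O[Li])c([Si](C)(C)C)c(OCOC)c1 | intermediate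
8 | 3,5-bis(methoxymethoxy)-2-(trimethylsilyl)phenyl trifluoromethanesulfonate | COCOc1cc(OS(=O)(=O)C(F)(F)F)c([Si](C)(C)C)c(OCOC)c1 | intermediate
9 | 4-iodophenol | Oc1ccc(I)cc1 | starting material
10 | prenyl bromide (1-bromo-3-methylbut-2-ene) | CC(C)=CCBr | starting material
11 | 4-iodo-2-(3-methylbut-2-enyl)phenol | CC(C)=CCc1cc(I)ccc1O | intermediate
12 | 4-iodo-2,6-bis(3-methylbut-2-enyl)phenol | CC(C)=CCc1cc(I)cc(CC=C(C)C)c1O | intermediate
13 | 5-iodo-2-(methoxymethoxy)-1,3-bis(3-methylbut-2-enyl)benzene | CC(C)=CCc1cc(I)cc(CC=C(C)C)c1OCOC | intermediate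
14 | propiolic acid (prop-2-ynoic acid) | C#CC(=O)O | starting material
15 | 3-[4-(methoxymethoxy)-3,5-bis(3-methylbut-2-enyl)phenyl]prop-2-ynoic acid | CC(C)=CCc1cc(C#CC(=O)O)cc(CC=C(C)C)c1OCOC | intermediate
16 | 3,5-bis(methoxymethoxy)benzyne (1,2-didehydro-3,5-bis(methoxymethoxy)benzene) | COCOC1=CC(OCOC)=CC#C1 | intermediate
17 | 1-[2-hydroxy-4,6-bis(methoxymethoxy)phenyl]-3-[4-(methoxymethoxy)-3,5-bis(3-methylbut-2-enyl)phenyl]prop-2-yn-1-one | COCOc1cc(O)c(C(=O)C#Cc2cc(CC=C(C)C)c(OCOC)c(CC=C(C)C)c2)c(OCOC)c1 | intermediate
18 | 5,7-bis(methoxymethoxy)-2-[4-(methoxymethoxy)-3,5-bis(3-methylbut-2-enyl)phenyl]chromen-4-one | CC(C)=CCc1cc(-c2cc(=O)c3c(OCOC)cc(OCOC)cc3o2)cc(CC=C(C)C)c1OCOC | intermediate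
19 | 3-lithio-5,7-bis(methoxymethoxy)-2-[4-(methoxymethoxy)-3,5-bis(3-methylbut-2-enyl)phenyl]chromen-4-one | CC(C)=CCc1cc(-c2oc3cc(OCOC)cc(OCOC)c3c(=O)c2[Li])cc(CC=C(C)C)c1OCOC | intermediate
20 | lithium trimethoxy{5,7-bis(methoxymethoxy)-2-[4-(methoxymethoxy)-3,5-bis(3-methylbut-2-enyl)phenyl]-4-oxochromen-3-yl}borate | CC(C)=CCc1cc(-c2oc3cc(OCOC)cc(OCOC)c3c(=O)c2[B-](OC)(OC)OC)cc(CC=C(C)C)c1OCOC.[Li+] | intermediate
21 | 3-hydroxy-5,7-bis(methoxymethoxy)-2-[4-(methoxymethoxy)-3,5-bis(3-methylbut-2-enyl)phenyl]chromen-4-one | CC(C)=CCc1cc(-c2oc3cc(OCOC)cc(OCOC)c3c(=O)c2O)cc(CC=C(C)C)c1OCOC | intermediate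
22 | 3,5,7-trihydroxy-2-[4-hydroxy-3,5-bis(3-methylbut-2-enyl)phenyl]chromen-4-one | CC(C)=CCc1cc(-c2oc3cc(O)cc(O)c3c(=O)c2O)cc(CC=C(C)C)c1O | target

**Step count**

Total: 10 steps. Longest linear sequence: 7 steps (steps 1, 2, 3, 4, 8, 9, 10, from phloroglucinol). The ring B branch (steps 5, 6, 7) joins at step 8; step 5 consumes two molecules of prenyl bromide.

**Steps most likely to fail**

Step 8.
- What may go wrong: the aryl anion is protonated before acyl transfer, so the reaction stops at the aryl ester; the caesium arylpropiolate decarboxylates at 125 °C; or the carboxylate attacks the wrong aryne carbon.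
- Fallback: the same ynone is made by organolithium acylation instead of aryne insertion, setting out from acid 15 and bromophenol 4.
- Acid 15 would be condensed with N,O-dimethylhydroxylamine hydrochloride (EDC hydrochloride, N-methylmorpholine, CH2Cl2) to N-methoxy-N-methyl-3-[4-(methoxymethoxy)-3,5-bis(3-methylbut-2-enyl)phenyl]prop-2-ynamide F1.
- Bromophenol 4 would be deprotonated with MeLi and exchanged with t-BuLi (THF, −78 °C) to lithium 2-lithio-3,5-bis(methoxymethoxy)phenoxide F2, which should add once to F1.
- Mildly acidic work-up would give ynone 17, now isolated. Diethylamine in ethanol, conditions under which such ynones are known to close in the 6-endo sense, would convert it into flavone 18, where the route is rejoined.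

Step 9.
- What may go wrong: the amide base removes a benzylic–allylic proton of a prenyl group or metalates ring A instead of C3, or the electron-rich flavonol is over-oxidised in the peroxide stage.
- Fallback: no carbanion is involved; methoxide addition is followed by alpha-oxygenation with trivalent iodine, setting out from flavone 18.
- PhI(OAc)2 and KOH in methanol (0 °C to rt) should add methoxide at C2, oxygenate the enolate at C3 and acetalise C4. The expected product is racemic cis-2,4,4-trimethoxy-5,7-bis(methoxymethoxy)-2-[4-(methoxymethoxy)-3,5-bis(3-methylbut-2-enyl)phenyl]chroman-3-ol F3 (2-methoxy and 3-hydroxy on the same face, one enantiomer drawn; both centres are erased in the next operation).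
- Exposure of F3 to the aq. HCl/MeOH of step 10 should hydrolyse the acetal, eliminate methanol across C2–C3 and cleave the MOM ethers, so the route is rejoined at target 22.

Step 2.
- What may go wrong: bromination para to the hydroxyl (between the two MOM ethers) or twofold bromination, which would carry the silyl group to the wrong carbon in step 4.
- Fallback: carbamate-directed ortho-metalation replaces electrophilic substitution, setting out from phenol 3.
- ClC(O)NEt2 and K2CO3 in MeCN would give 3,5-bis(methoxymethoxy)phenyl N,N-diethylcarbamate F4.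
- s-BuLi/TMEDA in THF at −78 °C should metalate the carbon between the carbamate (the stronger director) and a MOM ether, giving 2-lithio-3,5-bis(methoxymethoxy)phenyl N,N-diethylcarbamate F5. This is trapped cold with Me3SiCl as 3,5-bis(methoxymethoxy)-2-(trimethylsilyl)phenyl N,N-diethylcarbamate F6.
- Reductive cleavage of the carbamate with Cp2Zr(H)Cl in THF would free 3,5-bis(methoxymethoxy)-2-(trimethylsilyl)phenol F7. Tf2O/pyridine in CH2Cl2 at 0 °C would convert it into triflate 8, where the route is rejoined with steps 3 and 4 bypassed.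

**Further compounds**

F1 | step 8 | N-methoxy-N-methyl-3-[4-(methoxymethoxy)-3,5-bis(3-methylbut-2-enyl)phenyl]prop-2-ynamide | CC(C)=CCc1cc(C#CC(=O)N(C)OC)cc(CC=C(C)C)c1OCOC
F2 | step 8 | lithium 2-lithio-3,5-bis(methoxymethoxy)phenoxide | [Li]Oc1cc(OCOC)cc(OCOC)c1[Li]
F3 | step 9 | racemic cis-2,4,4-trimethoxy-5,7-bis(methoxymethoxy)-2-[4-(methoxymethoxy)-3,5-bis(3-methylbut-2-enyl)phenyl]chroman-3-ol | CO[C@@]1(c2cc(CC=C(C)C)c(OCOC)c(CC=C(C)C)c2)Oc2cc(OCOC)cc(OCOC)c2C(OC)(OC)[C@H]1O
F4 | step 2 | 3,5-bis(methoxymethoxy)phenyl N,N-diethylcarbamate | CCN(CC)C(=O)Oc1cc(OCOC)cc(OCOC)c1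
F5 | step 2 | 2-lithio-3,5-bis(methoxymethoxy)phenyl N,N-diethylcarbamate | CCN(CC)C(=O)Oc1cc(OCOC)cc(OCOC)c1[Li]
F6 | step 2 | 3,5-bis(methoxymethoxy)-2-(trimethylsilyl)phenyl N,N-diethylcarbamate | CCN(CC)C(=O)Oc1cc(OCOC)cc(OCOC)c1[Si](C)(C)C
F7 | step 2 | 3,5-bis(methoxymethoxy)-2-(trimethylsilyl)phenol | COCOc1cc(O)c([Si](C)(C)C)c(OCOC)c1
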